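The oxolane is cut at both bonds of C5, the only ring carbon without a substituent, which sits between O1 and C4: O1–C5 and C4–C5. C5 is delivered as a formaldehyde unit that is condensed onto the C2 benzylic oxygen and then captured by an allylsilane at C4. One operation therefore closes the ring, forms two skeletal bonds and leaves a vinyl group on C4 as the precursor of the aroyl group. The precursor is an anti 1-aryl-2-(silyloxymethyl)pent-3-enyl silyl ether with a terminal trimethylsilyl group, carrying C2 and C3 in their final configuration; C4 is adjusted later by enolisation.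

Key step: step 4

Remark on the chemistry: the vinyl carbonate of step 1 is used as the racemate because its stereocentre is erased on ionisation; the E/Z mixture expected from the metathesis is carried forward, since both alkene isomers close to the same ring and C4 is equilibrated in step 8.

Step 1
Reactants: 1 3-(benzyloxy)-4-methoxybenzaldehyde (O-benzylisovanillin); 2 4-vinyl-1,3-dioxolan-2-one (racemic)
Product: 3 (1S,2R)-1-[3-(benzyloxy)-4-methoxyphenyl]-2-ethenylpropane-1,3-diol (anti)
Conditions: [Ir(cod)Cl]2 (2.5 mol %), SEGPHOS (5 mol %; the antipode that gives the 1S,2R diol), 4-cyano-3-nitrobenzoic acid (10 mol %), K3PO4 (cat.), i-PrOH (2 equiv), THF, 70 °C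
Reagents that add atoms: none
Why: Iridium-catalysed transfer-hydrogenative carbonyl (hydroxymethyl)allylation: the carbonate ionises with loss of CO2 to an (E)-σ-allyl iridium species that adds to the aldehyde through a closed chair transition state, which sets C1 and C2 together as the anti pair, while the ligand antipode directs attack to the Si face of the aldehyde (1S,2R).

Step 2
Reactants: 3 (1S,2R)-1-[3-(benzyloxy)-4-methoxyphenyl]-2-ethenylpropane-1,3-diol; 4 allyltrimethylsilane
Product: 5 (1S,2R,3E)-1-[3-(benzyloxy)-4-methoxyphenyl]-2-(hydroxymethyl)-5-(trimethylsilyl)pent-3-en-1-ol (E-major)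
Conditions: 4 (5 equiv), second-generation Grubbs catalyst (H2IMes)(PCy3)Cl2Ru=CHPh (5 mol %), CH2Cl2, 40 °C
Reagents that add atoms: none
Why: Olefin cross-metathesis of a terminal alkene with an excess of allylsilane tolerates the free hydroxyls, touches no stereocentre and should give mainly the E allylsilane, whose geometry is not critical.

Step 3
Reactants: 5 (1S,2R,3E)-1-[3-(benzyloxy)-4-methoxyphenyl]-2-(hydroxymethyl)-5-(trimethylsilyl)pent-3-en-1-ol
Product: 7 (1S,2R,3E)-1-[3-(benzyloxy)-4-methoxyphenyl]-2-[(tert-butyldiphenylsilyloxy)methyl]-5-(trimethylsilyl)pent-3-en-1-ol trimethylsilyl ether, via primary TBDPS ether 6 (not isolated)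
Conditions: TBDPSCl (1.05 equiv), imidazole (4 equiv), CH2Cl2, 0 °C; then TMSCl (1.5 equiv), 0 °C → rt; chromatography on Et3N-deactivated silica
Reagents that add atoms: tert-butyl(chloro)diphenylsilane, CC(C)(C)[Si](Cl)(c1ccccc1)c1ccccc1; chlorotrimethylsilane, C[Si](C)(C)Cl
Why: Chemoselective silylation (the bulky chlorosilane takes only the primary hydroxyl, the small one then caps the hindered benzylic hydroxyl) gives a precursor whose benzylic oxygen can exchange with an acetal without releasing acid and whose primary oxygen is too hindered and too weakly basic to compete for the one-carbon unit.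

Step 4
Reactants: 7 (1S,2R,3E)-1-[3-(benzyloxy)-4-methoxyphenyl]-2-[(tert-butyldiphenylsilyloxy)methyl]-5-(trimethylsilyl)pent-3-en-1-ol trimethylsilyl ether; 8 dimethoxymethane
Product: 10 (2S,3R,4S)-2-[3-(benzyloxy)-4-methoxyphenyl]-3-[(tert-butyldiphenylsilyloxy)methyl]-4-ethenyloxolane (all-trans), via methoxymethyl acetal 9 (not isolated)
Conditions: 8 (5 equiv), TMSOTf (0.2 equiv), 2,6-di-tert-butyl-4-methylpyridine (0.3 equiv), CH2Cl2 (0.02 M), −78 → −30 °C; Et3N quench
Reagents that add atoms: none
Why: TMSOTf ionises dimethoxymethane, the benzylic silyl ether exchanges into the methoxymethyl acetal 9, and loss of its methoxy group as TMSOMe gives the O1=C5H2 oxocarbenium ion, which the allylsilane attacks through its γ-carbon (C4); the β-silyl cation then loses silicon to leave the vinyl group and regenerate TMSOTf. The closest known reaction type is the intramolecular silyl-modified Sakurai (Prins–Sakurai) condensation of hydroxy allylsilane silyl ethers with aldehydes or acetals to 3-vinyl oxolanes. The oxolane closes by C4–C5 bond formation, 5-exo-trig with respect to the allylsilane alkene and endo with respect to the C5=O1 bond. The one new stereocentre, C4, is controlled by C3 through an envelope transition state in which the C2 aryl group, the C3 silyloxymethyl arm and the alkene arm are pseudo-equatorial, placing the vinyl group trans to the C3 arm; a minor C4 epimer is harmless because C4 is equilibrated in step 8. The step needs acetal ionisation to win over ionisation of the electron-rich benzylic C2–O bond and over protodesilylation; the substrate secures this with the preformed TMS ether (exchange without free acid), the non-participating TBDPS ether on the primary oxygen and the β-silicon effect that fixes attack at C4, supported by catalytic TMSOTf, a hindered base and low temperature. Should the C2–O1 bond reopen after closure, re-closure should return the same, more stable 2,3-trans ring.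

Step 5
Reactants: 10 (2S,3R,4S)-2-[3-(benzyloxy)-4-methoxyphenyl]-3-[(tert-butyldiphenylsilyloxy)methyl]-4-ethenyloxolane
Product: 11 (3S,4R,5S)-5-[3-(benzyloxy)-4-methoxyphenyl]-4-[(tert-butyldiphenylsilyloxy)methyl]oxolane-3-carbaldehyde
Conditions: OsO4 (2 mol %), NaIO4 (4 equiv), 2,6-lutidine (2 equiv), 1,4-dioxane–H2O (3:1), rt
Reagents that add atoms: osmium tetroxide OsO4, O=[Os](=O)(=O)=O (oxygen carrier, reoxidised by sodium periodate NaIO4, [Na+].[O-]I(=O)(=O)=O)
Why: Lemieux–Johnson oxidative cleavage (dihydroxylation followed by periodate glycol cleavage) is selective for the monosubstituted alkene over the alkoxyarenes and silyl ether and turns the vinyl carbon into the future carbonyl carbon.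

Step 6
Reactants: 12 5-bromo-2-methoxyphenol
Product: 13 2-(benzyloxy)-4-bromo-1-methoxybenzene
Conditions: BnBr (1.1 equiv), K2CO3 (1.5 equiv), DMF, rt
Reagents that add atoms: benzyl bromide, BrCc1ccccc1
Why: Williamson etherification masks the phenol of ring B so that the aryl bromide can be turned into a Grignard reagent.

Step 7
Reactants: 13 2-(benzyloxy)-4-bromo-1-methoxybenzene; 11 (3S,4R,5S)-5-[3-(benzyloxy)-4-methoxyphenyl]-4-[(tert-butyldiphenylsilyloxy)methyl]oxolane-3-carbaldehyde
Product: 15 [3-(benzyloxy)-4-methoxyphenyl]{(3S,4R,5S)-5-[3-(benzyloxy)-4-methoxyphenyl]-4-[(tert-butyldiphenylsilyloxy)methyl]oxolan-3-yl}methanol (both carbinol epimers), via arylmagnesium bromide 14 (not isolated)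
Conditions: 13 (1.5 equiv), Mg turnings, I2 (cat.), THF, 45 °C; then 11, THF, −78 → −20 °C; aq. NH4Cl
Reagents that add atoms: none
Why: Grignard formation and 1,2-addition to the aldehyde at low temperature should outrun enolisation; the new carbinol centre is uncontrolled and is removed in step 8.

Step 8
Reactants: 15 [3-(benzyloxy)-4-methoxyphenyl]{(3S,4R,5S)-5-[3-(benzyloxy)-4-methoxyphenyl]-4-[(tert-butyldiphenylsilyloxy)methyl]oxolan-3-yl}methanol
Product: 16 [3-(benzyloxy)-4-methoxyphenyl]{(3S,4R,5S)-5-[3-(benzyloxy)-4-methoxyphenyl]-4-[(tert-butyldiphenylsilyloxy)methyl]oxolan-3-yl}methanone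
Conditions: Dess–Martin periodinane (1.3 equiv), CH2Cl2, 0 °C → rt; aqueous work-up; then DBU (0.2 equiv), CH2Cl2, rt
Reagents that add atoms: none
Why: Dess–Martin oxidation of the benzylic carbinol gives the aryl ketone, and base-mediated enolisation then equilibrates C4 (α to the ketone) to the all-trans isomer with the aroyl group anti to the C3 arm; ring opening by β-elimination is stereoelectronically disfavoured because the C5–O1 bond lies in the ring plane.

Step 9
Reactants: 16 [3-(benzyloxy)-4-methoxyphenyl]{(3S,4R,5S)-5-[3-(benzyloxy)-4-methoxyphenyl]-4-[(tert-butyldiphenylsilyloxy)methyl]oxolan-3-yl}methanone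
Product: 17 [3-(benzyloxy)-4-methoxyphenyl]{(3S,4R,5S)-5-[3-(benzyloxy)-4-methoxyphenyl]-4-(hydroxymethyl)oxolan-3-yl}methanone
Conditions: TBAF (3 equiv), AcOH (3 equiv), THF, 0 °C → rt
Reagents that add atoms: none
Why: Fluoride-mediated desilylation, buffered with acetic acid so that the β-alkoxy ketone is not exposed to strong base.

Step 10
Reactants: 17 [3-(benzyloxy)-4-methoxyphenyl]{(3S,4R,5S)-5-[3-(benzyloxy)-4-methoxyphenyl]-4-(hydroxymethyl)oxolan-3-yl}methanone
Product: 18 (3-hydroxy-4-methoxyphenyl)[(3S,4R,5S)-5-(3-hydroxy-4-methoxyphenyl)-4-(hydroxymethyl)oxolan-3-yl]methanone (CNP0234761.1)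
Conditions: H2 (1 atm), 10 % Pd/C, EtOAc–EtOH (3:1), rt; stopped at full conversion
Reagents that add atoms: none
Why: Catalytic hydrogenolysis of the two aryl benzyl ethers is fast under neutral conditions, so the aryl ketone and the benzylic C2–O1 bond should survive if the reaction is not prolonged.

Compound list
1 | 3-(benzyloxy)-4-methoxybenzaldehyde (O-benzylisovanillin) | COc1ccc(C=O)cc1OCc1ccccc1 | starting material
2 | 4-vinyl-1,3-dioxolan-2-one (racemic) | C=CC1COC(=O)O1 | starting material
3 | (1S,2R)-1-[3-(benzyloxy)-4-methoxyphenyl]-2-ethenylpropane-1,3-diol | C=C[C@H](CO)[C@H](O)c1ccc(OC)c(OCc2ccccc2)c1 | intermediate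
4 | allyltrimethylsilane | C=CC[Si](C)(C)C | starting material
5 | (1S,2R,3E)-1-[3-(benzyloxy)-4-methoxyphenyl]-2-(hydroxymethyl)-5-(trimethylsilyl)pent-3-en-1-ol | C[Si](C)(C)C/C=C/[C@H](CO)[C@H](O)c1ccc(OC)c(OCc2ccccc2)c1 | intermediate
6 | (1S,2R,3E)-1-[3-(benzyloxy)-4-methoxyphenyl]-2-[(tert-butyldiphenylsilyloxy)methyl]-5-(trimethylsilyl)pent-3-en-1-ol | C[Si](C)(C)C/C=C/[C@H](CO[Si](c1ccccc1)(c1ccccc1)C(C)(C)C)[C@H](O)c1ccc(OC)c(OCc2ccccc2)c1 | intermediate (not isolated)
7 | (1S,2R,3E)-1-[3-(benzyloxy)-4-methoxyphenyl]-2-[(tert-butyldiphenylsilyloxy)methyl]-5-(trimethylsilyl)pent-3-en-1-ol trimethylsilyl ether (key-step precursor) | C[Si](C)(C)C/C=C/[C@H](CO[Si](c1ccccc1)(c1ccccc1)C(C)(C)C)[C@H](O[Si](C)(C)C)c1ccc(OC)c(OCc2ccccc2)c1 | intermediate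
8 | dimethoxymethane | COCOC | starting material
9 | methoxymethyl acetal of 6 (benzylic O–CH2–OMe) | C[Si](C)(C)C/C=C/[C@H](CO[Si](c1ccccc1)(c1ccccc1)C(C)(C)C)[C@H](OCOC)c1ccc(OC)c(OCc2ccccc2)c1 | intermediate (not isolated)
10 | (2S,3R,4S)-2-[3-(benzyloxy)-4-methoxyphenyl]-3-[(tert-butyldiphenylsilyloxy)methyl]-4-ethenyloxolane (key-step product) | C=C[C@@H]1CO[C@H](c2ccc(OC)c(OCc3ccccc3)c2)[C@H]1CO[Si](c1ccccc1)(c1ccccc1)C(C)(C)C | intermediate
11 | (3S,4R,5S)-5-[3-(benzyloxy)-4-methoxyphenyl]-4-[(tert-butyldiphenylsilyloxy)methyl]oxolane-3-carbaldehyde | O=C[C@@H]1CO[C@H](c2ccc(OC)c(OCc3ccccc3)c2)[C@H]1CO[Si](c1ccccc1)(c1ccccc1)C(C)(C)C | intermediate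
12 | 5-bromo-2-methoxyphenol | COc1ccc(Br)cc1O | starting material
13 | 2-(benzyloxy)-4-bromo-1-methoxybenzene | COc1ccc(Br)cc1OCc1ccccc1 | intermediate
14 | [3-(benzyloxy)-4-methoxyphenyl]magnesium bromide | COc1ccc([Mg]Br)cc1OCc1ccccc1 | intermediate (not isolated)
15 | [3-(benzyloxy)-4-methoxyphenyl]{(3S,4R,5S)-5-[3-(benzyloxy)-4-methoxyphenyl]-4-[(tert-butyldiphenylsilyloxy)methyl]oxolan-3-yl}methanol (carbinol epimers) | COc1ccc(C(O)[C@@H]2CO[C@H](c3ccc(OC)c(OCc4ccccc4)c3)[C@H]2CO[Si](c2ccccc2)(c2ccccc2)C(C)(C)C)cc1OCc1ccccc1 | intermediate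
16 | [3-(benzyloxy)-4-methoxyphenyl]{(3S,4R,5S)-5-[3-(benzyloxy)-4-methoxyphenyl]-4-[(tert-butyldiphenylsilyloxy)methyl]oxolan-3-yl}methanone | COc1ccc(C(=O)[C@@H]2CO[C@H](c3ccc(OC)c(OCc4ccccc4)c3)[C@H]2CO[Si](c2ccccc2)(c2ccccc2)C(C)(C)C)cc1OCc1ccccc1 | intermediate
17 | [3-(benzyloxy)-4-methoxyphenyl]{(3S,4R,5S)-5-[3-(benzyloxy)-4-methoxyphenyl]-4-(hydroxymethyl)oxolan-3-yl}methanone | COc1ccc(C(=O)[C@@H]2CO[C@H](c3ccc(OC)c(OCc4ccccc4)c3)[C@H]2CO)cc1OCc1ccccc1 | intermediate
18 | (3-hydroxy-4-methoxyphenyl)[(3S,4R,5S)-5-(3-hydroxy-4-methoxyphenyl)-4-(hydroxymethyl)oxolan-3-yl]methanone | COc1ccc(C(=O)[C@@H]2CO[C@H](c3ccc(OC)c(O)c3)[C@H]2CO)cc1O | target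

Total step count: 10. Longest linear sequence: 9 steps (steps 1–5 and 7–10, from 1); step 6 is a one-step side branch.

Steps most likely to fail

Step 4. The formaldehyde acetal ionises slowly, so ionisation of the electron-rich benzylic C2–O bond (followed by elimination, cyclopropane formation or capture of methanol) or intermolecular methoxymethylation of the allylsilane may outrun formation of the O1=C5 oxocarbenium ion. The fallback is a stepwise α-acetoxy ether Prins–Sakurai closure that sets out from 6, isolated by leaving TMSCl out of step 3. The benzylic hydroxyl is formylated (acetic formic anhydride, pyridine, 0 °C) to the formate F1. Reduction with iBu2AlH at −78 °C and trapping of the aluminium hemiacetal with Ac2O, pyridine and DMAP (reductive acetylation of an ester) gives the acetoxymethyl ether F2. Catalytic TMSOTf in CH2Cl2 at −78 °C then ionises the acetate, which leaves far more readily than methoxide and at a temperature where the benzylic bond should be inert, and the allylsilane closes the ring to 10, where the route is rejoined. O1–C5 is thus made without acid and only C4–C5 is left to the Lewis acid.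

Step 2. Metathesis of the branched terminal alkene flanked by two hydroxyls may be slow, so that self-metathesis of allyltrimethylsilane, catalyst decay or double-bond migration take over. The fallback builds the allylsilane by Wittig olefination and sets out from 3. Silylation exactly as in step 3 gives the bis-silyl ether F3. Ozonolysis (O3, CH2Cl2, −78 °C; PPh3) gives the aldehyde F4. Reaction with Ph3P=CHCH2SiMe3 (from (2-trimethylsilylethyl)triphenylphosphonium iodide and n-BuLi, THF, −78 °C) gives the Z-rich allylsilane F5. F5 is taken through step 4 in place of 7 and rejoins the route at 10, the alkene geometry being immaterial.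

Step 10. Hydrogenolysis of the benzylic C2–O1 bond of the oxolane or reduction of the aryl ketone may compete with cleavage of the benzyl ethers. The fallback is a non-reductive debenzylation that sets out from 17: BCl3 with pentamethylbenzene as benzyl cation scavenger in CH2Cl2 at −78 °C, quenched with methanol, should give 18 directly. It makes no new compound (F0).

Further compounds
F1 | step 4 | (1S,2R,3E)-1-[3-(benzyloxy)-4-methoxyphenyl]-2-[(tert-butyldiphenylsilyloxy)methyl]-5-(trimethylsilyl)pent-3-en-1-yl formate | C[Si](C)(C)C/C=C/[C@H](CO[Si](c1ccccc1)(c1ccccc1)C(C)(C)C)[C@H](OC=O)c1ccc(OC)c(OCc2ccccc2)c1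
F2 | step 4 | {[(1S,2R,3E)-1-[3-(benzyloxy)-4-methoxyphenyl]-2-[(tert-butyldiphenylsilyloxy)methyl]-5-(trimethylsilyl)pent-3-en-1-yl]oxy}methyl acetate | C[Si](C)(C)C/C=C/[C@H](CO[Si](c1ccccc1)(c1ccccc1)C(C)(C)C)[C@H](OCOC(C)=O)c1ccc(OC)c(OCc2ccccc2)c1
F3 | step 2 | (1S,2R)-1-[3-(benzyloxy)-4-methoxyphenyl]-2-[(tert-butyldiphenylsilyloxy)methyl]but-3-en-1-ol trimethylsilyl ether | C=C[C@H](CO[Si](c1ccccc1)(c1ccccc1)C(C)(C)C)[C@H](O[Si](C)(C)C)c1ccc(OC)c(OCc2ccccc2)c1
F4 | step 2 | (2R,3S)-3-[3-(benzyloxy)-4-methoxyphenyl]-2-[(tert-butyldiphenylsilyloxy)methyl]-3-(trimethylsilyloxy)propanal | O=C[C@H](CO[Si](c1ccccc1)(c1ccccc1)C(C)(C)C)[C@H](O[Si](C)(C)C)c1ccc(OC)c(OCc2ccccc2)c1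
F5 | step 2 | (1S,2R,3Z)-1-[3-(benzyloxy)-4-methoxyphenyl]-2-[(tert-butyldiphenylsilyloxy)methyl]-5-(trimethylsilyl)pent-3-en-1-ol trimethylsilyl ether | C[Si](C)(C)C/C=C\[C@H](CO[Si](c1ccccc1)(c1ccccc1)C(C)(C)C)[C@H](O[Si](C)(C)C)c1ccc(OC)c(OCc2ccccc2)c1
F0 | step 10 | none | none
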